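**Strategy**

Everything rests on disconnecting ring C between the carbonyl carbon C4 and the ring A carbon C4a. C4a lies ortho to the ether oxygen O1 and para to the C7 oxygen, exactly where 4-bromoresorcinol carries its bromine, so the halogen marks the site of bond formation. In the key step bromine–lithium exchange generates an aryllithium at C4a that attacks a Weinreb amide carbon (C4), a Parham cyclisation that closes the pyranone ring at low temperature without acid, sparing both prenyl groups and the C2 stereocentre. The precursor is an open-chain (S)-3-aryl-3-(2-bromoaryloxy)propanoic Weinreb amide; its C2–O1 bond comes from Mitsunobu inversion of an (R)-carbinol made by copper-catalysed asymmetric β-borylation.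

Key step: step 7

Assumption: the (S,Rp)-Josiphos ligand named in step 4 is taken to deliver the (R)-boronate 7; should the sense of induction prove opposite, its commercially available mirror image is used instead.

**Route**

Step 1
Reactants: 1 4-iodophenol; 2 prenyl bromide (1-bromo-3-methylbut-2-ene), used twice (2.2 equiv in all)
Product: 3 4-iodo-2,6-bis(3-methylbut-2-en-1-yl)phenol
Conditions: NaH (2.2 equiv), toluene, 0 °C; then prenyl bromide (2.2 equiv), rt
Reagents that add atoms: prenyl bromide (the second equivalent of 2, which supplies the second prenyl group), CC(C)=CCBr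
Why: In non-polar toluene the sodium phenoxide reacts as a tight ion pair, so each of the two equivalents of the allylic bromide should alkylate an ortho carbon and not oxygen (ortho C-alkylation of an ambident phenoxide, followed by tautomerisation and renewed deprotonation), and with the para position blocked by iodine the two successive alkylations should give the 2,6-diprenylphenol.

Step 2
Reactants: 3 4-iodo-2,6-bis(3-methylbut-2-en-1-yl)phenol
Product: 4 tert-butyl[4-iodo-2,6-bis(3-methylbut-2-en-1-yl)phenoxy]dimethylsilane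
Conditions: TBSCl, imidazole, DMAP (cat.), DMF, 50 °C
Reagents that add atoms: tert-butyldimethylsilyl chloride, CC(C)(C)[Si](C)(C)Cl
Why: Imidazole-promoted O-silylation of the phenol should proceed with mild heating despite the two flanking prenyl groups, and the resulting hindered aryl silyl ether should then be robust towards the mildly basic steps that follow.

Step 3
Reactants: 4 tert-butyl[4-iodo-2,6-bis(3-methylbut-2-en-1-yl)phenoxy]dimethylsilane; 5 N-methoxy-N-methylacrylamide
Product: 6 (E)-3-[4-(tert-butyldimethylsilyloxy)-3,5-bis(3-methylbut-2-en-1-yl)phenyl]-N-methoxy-N-methylprop-2-enamide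
Conditions: Pd(OAc)2 (5 mol%), P(o-tol)3 (10 mol%), Et3N, DMF, 90 °C
Reagents that add atoms: none
Why: Mizoroki–Heck reaction, in which oxidative addition of the aryl iodide to zerovalent palladium, syn insertion of the electron-poor acrylamide and syn β-hydride elimination should give the (E)-enamide, the isolated trisubstituted prenyl alkenes inserting far more slowly.

Step 4
Reactants: 6 (E)-3-[4-(tert-butyldimethylsilyloxy)-3,5-bis(3-methylbut-2-en-1-yl)phenyl]-N-methoxy-N-methylprop-2-enamide
Product: 8 (R)-3-[4-(tert-butyldimethylsilyloxy)-3,5-bis(3-methylbut-2-en-1-yl)phenyl]-3-hydroxy-N-methoxy-N-methylpropanamide, via boronate 7 (not isolated)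
Conditions: CuCl (3 mol%), NaOt-Bu (5 mol%), (S)-1-[(Rp)-2-(diphenylphosphino)ferrocenyl]ethyldicyclohexylphosphine (3 mol%), B2pin2 (1.1 equiv), MeOH (2 equiv), THF, rt; then NaBO3·4H2O, THF/H2O, rt
Reagents that add atoms: bis(pinacolato)diboron, CC1(C)OB(OC1(C)C)B1OC(C)(C)C(C)(C)O1 (boron of 7); sodium perborate tetrahydrate, [Na+].[Na+].O[B-]1(O)OO[B-](O)(O)OO1 (hydroxyl oxygen of 8)
Why: Copper-catalysed enantioselective conjugate borylation, in which the Josiphos-ligated copper–boryl species selects one face of the (E)-enamide and places boron on the benzylic carbon to set the (R) centre of 7, methanol protonates the copper enolate, and perborate oxidation then replaces boron by hydroxyl with retention through a 1,2-boronate shift.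

Step 5
Reactants: 9 4-bromoresorcinol (4-bromobenzene-1,3-diol)
Product: 10 2-bromo-5-(tert-butyldimethylsilyloxy)phenol
Conditions: TBSCl (1.0 equiv), imidazole, CH2Cl2, 0 °C
Reagents that add atoms: tert-butyldimethylsilyl chloride, CC(C)(C)[Si](C)(C)Cl
Why: Sterically controlled monosilylation, in which one equivalent of the bulky chlorosilane should react at the unhindered hydroxyl para to bromine and leave free the hydroxyl that is flanked by bromine, which is the one needed for the ether bond.

Step 6
Reactants: 8 (R)-3-[4-(tert-butyldimethylsilyloxy)-3,5-bis(3-methylbut-2-en-1-yl)phenyl]-3-hydroxy-N-methoxy-N-methylpropanamide; 10 2-bromo-5-(tert-butyldimethylsilyloxy)phenol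
Product: 11 (S)-3-[2-bromo-5-(tert-butyldimethylsilyloxy)phenoxy]-3-[4-(tert-butyldimethylsilyloxy)-3,5-bis(3-methylbut-2-en-1-yl)phenyl]-N-methoxy-N-methylpropanamide
Conditions: PPh3, DIAD, toluene, 0 °C to rt
Reagents that add atoms: none
Why: Mitsunobu etherification, in which the acidic ortho-bromophenol displaces the alkoxyphosphonium group at the benzylic carbon by SN2 with inversion, turning (R)-8 into the (S)-ether; ionisation should be held back because the silyloxy group, twisted out of conjugation by its two prenyl neighbours, donates only weakly, and elimination because amide α-hydrogens are weakly acidic.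

Step 7
Reactants: 11 (S)-3-[2-bromo-5-(tert-butyldimethylsilyloxy)phenoxy]-3-[4-(tert-butyldimethylsilyloxy)-3,5-bis(3-methylbut-2-en-1-yl)phenyl]-N-methoxy-N-methylpropanamide
Product: 14 (S)-7-(tert-butyldimethylsilyloxy)-2-[4-(tert-butyldimethylsilyloxy)-3,5-bis(3-methylbut-2-en-1-yl)phenyl]chroman-4-one, via aryllithium 12 (not isolated), via lithium hemiaminal alkoxide 13 (not isolated)
Conditions: t-BuLi (2.05 equiv), THF, −90 to −78 °C; then sat. aq. NH4Cl, −78 °C to rt
Reagents that add atoms: tert-butyllithium, [Li]C(C)(C)C (lithium of 12 and 13 only; no atom of 14)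
Why: tert-Butyllithium should exchange the aryl bromine for lithium far faster than it deprotonates or adds to the amide (the second equivalent destroys the tert-butyl bromide), and aryllithium 12, whose carbanionic carbon is the future C4a, adds to the amide carbonyl carbon C4 to give the N-methoxy-chelated tetrahedral alkoxide 13, which persists until the quench and then collapses to ketone 14, so no second addition can occur. The closest known reaction type is the Parham cyclisation, the intramolecular acylation of an aryllithium made by halogen–lithium exchange by a tethered carboxylic acid derivative, for which Weinreb amides are known acceptors and chroman-4-ones known products. Ring C closes in the 6-exo-trig mode, its six atoms being C4a, C8a, O1, C2, C3 and C4 with the carbonyl oxygen exocyclic. No stereocentre is created in the product (the hemiaminal carbon of 13 is lost on work-up), and the C2 centre set in step 6 is carried through because no bond to C2 is broken and the cold aprotic medium offers no retro-oxa-Michael pathway. The step needs regioselectivity for C4a over C8, the other carbon flanking C8a, which the bromine inherited from 4-bromoresorcinol guarantees, and chemoselectivity for exchange and acylation over proton transfer from the C3 methylene (which would expel the phenoxide), which the low temperature, the hindered base and the fast six-membered closure should secure.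

Step 8
Reactants: 14 (S)-7-(tert-butyldimethylsilyloxy)-2-[4-(tert-butyldimethylsilyloxy)-3,5-bis(3-methylbut-2-en-1-yl)phenyl]chroman-4-one
Product: 15 (S)-7-hydroxy-2-[4-hydroxy-3,5-bis(3-methylbut-2-en-1-yl)phenyl]chroman-4-one (the target flavanone)
Conditions: Bu4NF/AcOH (1:1, 3 equiv), THF, 0 °C
Reagents that add atoms: none
Why: Fluoride-induced cleavage of both aryl silyl ethers, buffered with acetic acid so that no free phenoxide builds up that could open ring C by a retro-oxa-Michael (quinone methide) pathway and racemise C2; the prenyl groups should be inert.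

**Compound list**

1 | 4-iodophenol | Oc1ccc(I)cc1 | starting material
2 | prenyl bromide (1-bromo-3-methylbut-2-ene) | CC(C)=CCBr | starting material
3 | 4-iodo-2,6-bis(3-methylbut-2-en-1-yl)phenol | CC(C)=CCc1cc(I)cc(CC=C(C)C)c1O | intermediate
4 | tert-butyl[4-iodo-2,6-bis(3-methylbut-2-en-1-yl)phenoxy]dimethylsilane | CC(C)=CCc1cc(I)cc(CC=C(C)C)c1O[Si](C)(C)C(C)(C)C | intermediate
5 | N-methoxy-N-methylacrylamide | C=CC(=O)N(C)OC | starting material
6 | (E)-3-[4-(tert-butyldimethylsilyloxy)-3,5-bis(3-methylbut-2-en-1-yl)phenyl]-N-methoxy-N-methylprop-2-enamide | CC(C)=CCc1cc(/C=C/C(=O)N(C)OC)cc(CC=C(C)C)c1O[Si](C)(C)C(C)(C)C | intermediate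
7 | (R)-3-[4-(tert-butyldimethylsilyloxy)-3,5-bis(3-methylbut-2-en-1-yl)phenyl]-N-methoxy-N-methyl-3-(4,4,5,5-tetramethyl-1,3,2-dioxaborolan-2-yl)propanamide (not isolated) | CC(C)=CCc1cc([C@@H](CC(=O)N(C)OC)B2OC(C)(C)C(C)(C)O2)cc(CC=C(C)C)c1O[Si](C)(C)C(C)(C)C | intermediate
8 | (R)-3-[4-(tert-butyldimethylsilyloxy)-3,5-bis(3-methylbut-2-en-1-yl)phenyl]-3-hydroxy-N-methoxy-N-methylpropanamide | CC(C)=CCc1cc([C@@H](CC(=O)N(C)OC)O)cc(CC=C(C)C)c1O[Si](C)(C)C(C)(C)C | intermediate
9 | 4-bromoresorcinol (4-bromobenzene-1,3-diol) | Oc1ccc(Br)c(O)c1 | starting material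
10 | 2-bromo-5-(tert-butyldimethylsilyloxy)phenol | Oc1cc(O[Si](C)(C)C(C)(C)C)ccc1Br | intermediate
11 | (S)-3-[2-bromo-5-(tert-butyldimethylsilyloxy)phenoxy]-3-[4-(tert-butyldimethylsilyloxy)-3,5-bis(3-methylbut-2-en-1-yl)phenyl]-N-methoxy-N-methylpropanamide | CC(C)=CCc1cc([C@H](CC(=O)N(C)OC)Oc2cc(O[Si](C)(C)C(C)(C)C)ccc2Br)cc(CC=C(C)C)c1O[Si](C)(C)C(C)(C)C | intermediate
12 | aryllithium from 11, lithium in place of bromine (not isolated) | CC(C)=CCc1cc([C@H](CC(=O)N(C)OC)Oc2cc(O[Si](C)(C)C(C)(C)C)ccc2[Li])cc(CC=C(C)C)c1O[Si](C)(C)C(C)(C)C | intermediate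
13 | lithium alkoxide of the cyclic C4 hemiaminal, (2S)-4-[methoxy(methyl)amino]chroman-4-olate, configuration at C4 undefined (not isolated) | CC(C)=CCc1cc([C@@H]2CC(O[Li])(N(C)OC)c3ccc(O[Si](C)(C)C(C)(C)C)cc3O2)cc(CC=C(C)C)c1O[Si](C)(C)C(C)(C)C | intermediate
14 | (S)-7-(tert-butyldimethylsilyloxy)-2-[4-(tert-butyldimethylsilyloxy)-3,5-bis(3-methylbut-2-en-1-yl)phenyl]chroman-4-one | CC(C)=CCc1cc([C@@H]2CC(=O)c3ccc(O[Si](C)(C)C(C)(C)C)cc3O2)cc(CC=C(C)C)c1O[Si](C)(C)C(C)(C)C | intermediate
15 | (S)-7-hydroxy-2-[4-hydroxy-3,5-bis(3-methylbut-2-en-1-yl)phenyl]chroman-4-one | CC(C)=CCc1cc([C@@H]2CC(=O)c3ccc(O)cc3O2)cc(CC=C(C)C)c1O | target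

**Step count and risks**

Total step count: 8. Longest linear sequence: 7 steps (steps 1, 2, 3, 4, 6, 7, 8); step 5 prepares the ring A fragment on a side branch.

Steps most likely to fail:

1. Step 6 (Mitsunobu etherification). The benzylic alkoxyphosphonium may ionise before the phenoxide arrives, eroding the configuration at C2, or the betaine may induce elimination back to the enamide. The fallback makes the C2–O1 bond by iridium-catalysed asymmetric allylic etherification instead, which never places a leaving group β to a carbonyl. It sets out from compound 4 and comes back to the route at compound 11. Mizoroki–Heck coupling of 4 with methyl acrylate (Pd(OAc)2, P(o-tol)3, Et3N, DMF, 90 °C) would give methyl (E)-3-[4-(tert-butyldimethylsilyloxy)-3,5-bis(3-methylbut-2-en-1-yl)phenyl]prop-2-enoate F1. Reduction with i-Bu2AlH (CH2Cl2, −78 °C) would give the (E)-cinnamyl alcohol F2, and methyl chloroformate with pyridine its methyl carbonate F3. The lithium phenoxide of 10 (from LiN(SiMe3)2) would then be allylated by F3 with [Ir(cod)Cl]2 and the phosphoramidite ligand O,O'-(Sa)-(1,1'-binaphthalene-2,2'-diyl)-N,N-bis[(S)-1-phenylethyl]phosphoramidite in THF, the ligand enantiomer being the one that gives the (S)-ether, so that the product should be the branched (S)-1-arylallyl aryl ether F4. Hydroboration of the terminal vinyl group with 9-BBN (the trisubstituted prenyl alkenes react far more slowly) and NaBO3·4H2O oxidation would give the primary alcohol F5, and oxidation with TEMPO (cat.) and PhI(OAc)2 in MeCN/H2O the carboxylic acid F6. Coupling of F6 with N,O-dimethylhydroxylamine hydrochloride (EDC·HCl, N-methylmorpholine, CH2Cl2, 0 °C) would give 11.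

2. Step 7 (Parham cyclisation). Proton transfer to the aryllithium from the C3 methylene or from C2–H may outrun acylation, leading to expulsion of the phenoxide or to simple protodebromination. The fallback closes the same C4–C4a bond from the electrophilic side, without a halogen. It sets out from compound 8 and comes back at compound 14. Mitsunobu reaction of 8 with purchased 3-(tert-butyldimethylsilyloxy)phenol F7 (PPh3, DIAD, toluene) would give the debromo (S)-aryl ether Weinreb amide F8. Reduction with i-Bu2AlH (THF, −78 °C) would give the (S)-aldehyde F9, and Pinnick oxidation (NaClO2, NaH2PO4, 2-methylbut-2-ene, t-BuOH/H2O) the (S)-carboxylic acid F10. Treatment of F10 with (CF3CO)2O in CH2Cl2 at 0 °C would form the mixed anhydride, and intramolecular Friedel–Crafts acylation should follow at the ring A carbon ortho to the ether oxygen and para to the silyloxy group, the less hindered of the two activated positions, to give 14.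

3. Step 1 (double ortho-prenylation). O-alkylation, arrest at the monoprenyl stage and over-alkylation to dienones may compete and leave little of the 2,6-dialkylated phenol. The fallback attaches the prenyl groups by cross-coupling instead. It sets out from compound 1 and comes back at compound 6. Mizoroki–Heck coupling of 1 with 5 (Pd(OAc)2, P(o-tol)3, Et3N, DMF) would give (E)-3-(4-hydroxyphenyl)-N-methoxy-N-methylprop-2-enamide F11. Double ortho-bromination with NBS (2 equiv, MeCN, 0 °C) would give the 3,5-dibromo-4-hydroxy compound F12, and silylation (TBSCl, imidazole, DMF) the silyl ether F13. Twofold Stille coupling of F13 with tributyl(3-methylbut-2-en-1-yl)stannane (Pd(PPh3)4, DMF, 100 °C) would give 6.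

**Further compounds**

F1 | step 6 | methyl (E)-3-[4-(tert-butyldimethylsilyloxy)-3,5-bis(3-methylbut-2-en-1-yl)phenyl]prop-2-enoate | COC(=O)/C=C/c1cc(CC=C(C)C)c(O[Si](C)(C)C(C)(C)C)c(CC=C(C)C)c1
F2 | step 6 | (E)-3-[4-(tert-butyldimethylsilyloxy)-3,5-bis(3-methylbut-2-en-1-yl)phenyl]prop-2-en-1-ol | OC/C=C/c1cc(CC=C(C)C)c(O[Si](C)(C)C(C)(C)C)c(CC=C(C)C)c1
F3 | step 6 | (E)-3-[4-(tert-butyldimethylsilyloxy)-3,5-bis(3-methylbut-2-en-1-yl)phenyl]prop-2-en-1-yl methyl carbonate | COC(=O)OC/C=C/c1cc(CC=C(C)C)c(O[Si](C)(C)C(C)(C)C)c(CC=C(C)C)c1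
F4 | step 6 | (S)-[4-bromo-3-({1-[4-(tert-butyldimethylsilyloxy)-3,5-bis(3-methylbut-2-en-1-yl)phenyl]prop-2-en-1-yl}oxy)phenoxy](tert-butyl)dimethylsilane | CC(C)=CCc1cc([C@H](C=C)Oc2cc(O[Si](C)(C)C(C)(C)C)ccc2Br)cc(CC=C(C)C)c1O[Si](C)(C)C(C)(C)C
F5 | step 6 | (S)-3-[2-bromo-5-(tert-butyldimethylsilyloxy)phenoxy]-3-[4-(tert-butyldimethylsilyloxy)-3,5-bis(3-methylbut-2-en-1-yl)phenyl]propan-1-ol | CC(C)=CCc1cc([C@H](CCO)Oc2cc(O[Si](C)(C)C(C)(C)C)ccc2Br)cc(CC=C(C)C)c1O[Si](C)(C)C(C)(C)C
F6 | step 6 | (S)-3-[2-bromo-5-(tert-butyldimethylsilyloxy)phenoxy]-3-[4-(tert-butyldimethylsilyloxy)-3,5-bis(3-methylbut-2-en-1-yl)phenyl]propanoic acid | CC(C)=CCc1cc([C@H](CC(=O)O)Oc2cc(O[Si](C)(C)C(C)(C)C)ccc2Br)cc(CC=C(C)C)c1O[Si](C)(C)C(C)(C)C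
F7 | step 7 | 3-(tert-butyldimethylsilyloxy)phenol (purchased) | Oc1cccc(O[Si](C)(C)C(C)(C)C)c1
F8 | step 7 | (S)-3-[3-(tert-butyldimethylsilyloxy)phenoxy]-3-[4-(tert-butyldimethylsilyloxy)-3,5-bis(3-methylbut-2-en-1-yl)phenyl]-N-methoxy-N-methylpropanamide | CC(C)=CCc1cc([C@H](CC(=O)N(C)OC)Oc2cccc(O[Si](C)(C)C(C)(C)C)c2)cc(CC=C(C)C)c1O[Si](C)(C)C(C)(C)C
F9 | step 7 | (S)-3-[3-(tert-butyldimethylsilyloxy)phenoxy]-3-[4-(tert-butyldimethylsilyloxy)-3,5-bis(3-methylbut-2-en-1-yl)phenyl]propanal | CC(C)=CCc1cc([C@H](CC=O)Oc2cccc(O[Si](C)(C)C(C)(C)C)c2)cc(CC=C(C)C)c1O[Si](C)(C)C(C)(C)C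
F10 | step 7 | (S)-3-[3-(tert-butyldimethylsilyloxy)phenoxy]-3-[4-(tert-butyldimethylsilyloxy)-3,5-bis(3-methylbut-2-en-1-yl)phenyl]propanoic acid | CC(C)=CCc1cc([C@H](CC(=O)O)Oc2cccc(O[Si](C)(C)C(C)(C)C)c2)cc(CC=C(C)C)c1O[Si](C)(C)C(C)(C)C
F11 | step 1 | (E)-3-(4-hydroxyphenyl)-N-methoxy-N-methylprop-2-enamide | CON(C)C(=O)/C=C/c1ccc(O)cc1
F12 | step 1 | (E)-3-(3,5-dibromo-4-hydroxyphenyl)-N-methoxy-N-methylprop-2-enamide | CON(C)C(=O)/C=C/c1cc(Br)c(O)c(Br)c1
F13 | step 1 | (E)-3-[3,5-dibromo-4-(tert-butyldimethylsilyloxy)phenyl]-N-methoxy-N-methylprop-2-enamide | CON(C)C(=O)/C=C/c1cc(Br)c(O[Si](C)(C)C(C)(C)C)c(Br)c1
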